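**Plan**

- Atom labels: ring A is C3–C4–C5(OH)–C6(Me)–C7; ring B is C2(Me)=C3–C7–C8(OH)–C9(Me)–C18–C19–C20; ring C is C9–C10–C11–C12(Me)–C17–C18; ring D is C12–C13–C14–C15(Me)2–C16–C17.
- Enabling feature: C9 is a quaternary carbon of ring C that carries a methyl group and the oxygen-bearing C8 and is bonded to C10. Read as the α-carbon of a C8 ester, it can be made by letting an ester enolate displace a C10 iodide that is tethered through C11–C12–C17–C18.
- Retrosynthetic cuts, in order: C2=C3 (ring B, reductive carbonyl coupling); C7–C8 (ring A alkenyllithium plus C8 aldehyde); C9–C10 (ring C, enolate cycloalkylation); C18–C19 and C18=C9 (conjugate addition to an alkylidene malonate); C12–C13 and C16–C17 (ring D, Diels–Alder).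
- Forward order: ring D, then the two side arms, then ring C (key step), then ring A is attached, and ring B is closed last.
- Stereochemistry: C12/C17 come from a catalyst-controlled Diels–Alder reaction of an (E)-dienophile; C18 from 1,3-allylic strain in the conjugate addition; C9 from the key step; C5 from (R)-4-silyloxycyclopentenone; C8 from a Felkin–Anh hydride reduction; C6/C7 from a hydroxyl-directed hydrogenation.

Key step: step 14

Assumption: the (S)-configured oxazaborolidinium catalyst is taken to give the (1R,6R) Diels–Alder adduct; if the facial sense proves to be the reverse, the (R)-catalyst is used.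

**Route**

Step 1
Reactants: 1 isoprene (2-methylbuta-1,3-diene); 2 ethyl (E)-3-methyl-4-oxobut-2-enoate
Product: 3 ethyl (1R,6R)-6-formyl-3,6-dimethylcyclohex-3-ene-1-carboxylate (formyl trans to ester; these are C12 and C17)
Conditions: (S)-3,3-diphenyl-1-(o-tolyl)tetrahydropyrrolo[1,2-c][1,3,2]oxazaborole·HNTf2 (20 mol%), CH2Cl2, −78 → −20 °C
Reagents that add atoms: none
Why: Enantioselective Diels–Alder reaction under chiral oxazaborolidinium catalysis; the catalyst binds the formyl group, so the methyl-bearing diene carbon should end para to C12, the (E)-geometry of 2 becomes the trans relation of formyl and ester, and the catalyst face sets the absolute configuration of C12 and C17.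

Step 2
Reactants: 3 ethyl (1R,6R)-6-formyl-3,6-dimethylcyclohex-3-ene-1-carboxylate
Product: 4 ethyl 6-ethenyl-3,6-dimethylcyclohex-3-ene-1-carboxylate (ring configuration of 3 retained; vinyl trans to ester)
Conditions: Ph3PCH3Br, KOt-Bu, THF, 0 °C
Reagents that add atoms: methyltriphenylphosphonium bromide, C[P+](c1ccccc1)(c1ccccc1)c1ccccc1.[Br-]
Why: Wittig methylenation of a non-enolisable α-quaternary aldehyde adds C10; the ester is inert to the ylide at 0 °C.

Step 3
Reactants: 4 ethyl 6-ethenyl-3,6-dimethylcyclohex-3-ene-1-carboxylate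
Product: 5 ethyl 6-(2-hydroxyethyl)-3,6-dimethylcyclohex-3-ene-1-carboxylate
Conditions: 9-BBN, THF, 0 → 40 °C; then H2O2, aq. NaOAc, 0 °C
Reagents that add atoms: hydrogen peroxide, OO
Why: Hydroboration–oxidation; 9-BBN adds anti-Markovnikov to the monosubstituted vinyl group only and leaves the trisubstituted ring alkene, and the buffered work-up spares the ester.

Step 4
Reactants: 5 ethyl 6-(2-hydroxyethyl)-3,6-dimethylcyclohex-3-ene-1-carboxylate
Product: 6 ethyl 3,6-dimethyl-6-[2-(triisopropylsilyloxy)ethyl]cyclohex-3-ene-1-carboxylate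
Conditions: i-Pr3SiCl, imidazole, DMF, rt
Reagents that add atoms: chlorotri(propan-2-yl)silane, CC(C)[Si](Cl)(C(C)C)C(C)C
Why: Silylation of the primary alcohol; the triisopropylsilyl ether has no arene for PtO2 to reduce and should withstand the acid, hydride, Lewis acid and base of steps 5–11.

Step 5
Reactants: 6 ethyl 3,6-dimethyl-6-[2-(triisopropylsilyloxy)ethyl]cyclohex-3-ene-1-carboxylate
Product: 7 ethyl 1,4-dimethyl-4-[2-(triisopropylsilyloxy)ethyl]bicyclo[4.1.0]heptane-3-carboxylate (either cyclopropane face)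
Conditions: Et2Zn, CH2I2, CH2Cl2, 0 °C → rt
Reagents that add atoms: diiodomethane, ICI
Why: Simmons–Smith (Furukawa) cyclopropanation of the only alkene, an electron-rich trisubstituted one; both face isomers converge in step 6.

Step 6
Reactants: 7 ethyl 1,4-dimethyl-4-[2-(triisopropylsilyloxy)ethyl]bicyclo[4.1.0]heptane-3-carboxylate
Product: 8 ethyl 2,5,5-trimethyl-2-[2-(triisopropylsilyloxy)ethyl]cyclohexane-1-carboxylate (ester trans to the silyloxyethyl arm)
Conditions: H2 (4 atm), PtO2, AcOH, rt
Reagents that add atoms: none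
Why: Hydrogenolysis of the cyclopropane cleaves the least substituted bond (CH2–C14), the classical conversion of a methylcyclopropane into a gem-dimethyl group (C15).

Step 7
Reactants: 8 ethyl 2,5,5-trimethyl-2-[2-(triisopropylsilyloxy)ethyl]cyclohexane-1-carboxylate
Product: 9 2,5,5-trimethyl-2-[2-(triisopropylsilyloxy)ethyl]cyclohexane-1-carbaldehyde (C12/C17 unchanged)
Conditions: i-Bu2AlH, CH2Cl2, −78 °C; aq. potassium sodium tartrate
Reagents that add atoms: none
Why: Partial reduction of a hindered ester; the tetrahedral aluminate should persist at −78 °C and release the C18 aldehyde on work-up, without base that could epimerise C17.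

Step 8
Reactants: 9 2,5,5-trimethyl-2-[2-(triisopropylsilyloxy)ethyl]cyclohexane-1-carbaldehyde; 10 dimethyl malonate
Product: 11 dimethyl 2-({2,5,5-trimethyl-2-[2-(triisopropylsilyloxy)ethyl]cyclohexyl}methylidene)propanedioate
Conditions: TiCl4, pyridine, THF, 0 °C → rt
Reagents that add atoms: none
Why: Knoevenagel condensation under Lehnert conditions, which suit hindered α-branched aldehydes and are mild enough at 0 °C to leave C17 intact; it forms C18=C9.

Step 9
Reactants: 11 dimethyl 2-({2,5,5-trimethyl-2-[2-(triisopropylsilyloxy)ethyl]cyclohexyl}methylidene)propanedioate; 12 2-(2-bromoethyl)-2-methyl-1,3-dioxolane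
Product: 14 dimethyl 2-{3-(2-methyl-1,3-dioxolan-2-yl)-1-[2,5,5-trimethyl-2-(2-triisopropylsilyloxyethyl)cyclohexyl]propyl}propanedioate, via Grignard reagent 13 (not isolated)
Conditions: 12, Mg, THF, 25 °C; then CuBr·SMe2 (10 mol%), 11, THF, −40 → −10 °C
Reagents that add atoms: none
Why: Copper-catalysed conjugate addition of a Grignard reagent to an alkylidene malonate forms C18–C19 and brings in C20, C2 (as ketal) and C1; 1,3-allylic strain with the cis ester holds C17–H in the plane of the double bond, so the nucleophile should enter anti to the quaternary C12 and set C18.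

Step 10
Reactants: 14 dimethyl 2-{3-(2-methyl-1,3-dioxolan-2-yl)-1-[2,5,5-trimethyl-2-(2-triisopropylsilyloxyethyl)cyclohexyl]propyl}propanedioate
Product: 15 dimethyl 2-methyl-2-{3-(2-methyl-1,3-dioxolan-2-yl)-1-[2,5,5-trimethyl-2-(2-triisopropylsilyloxyethyl)cyclohexyl]propyl}propanedioate
Conditions: NaH, MeI, THF/DMF, 0 °C → rt
Reagents that add atoms: iodomethane, CI
Why: C-Methylation of a malonate anion installs the C9 methyl group.

Step 11
Reactants: 15 dimethyl 2-methyl-2-{3-(2-methyl-1,3-dioxolan-2-yl)-1-[2,5,5-trimethyl-2-(2-triisopropylsilyloxyethyl)cyclohexyl]propyl}propanedioate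
Product: 16 methyl 2-methyl-5-(2-methyl-1,3-dioxolan-2-yl)-3-[2,5,5-trimethyl-2-(2-triisopropylsilyloxyethyl)cyclohexyl]pentanoate (both C9 epimers)
Conditions: LiCl, H2O, DMSO, 160 °C
Reagents that add atoms: none
Why: Krapcho dealkoxycarbonylation of a disubstituted dimethyl malonate under neutral conditions that the dioxolane tolerates; the C9 configuration is irrelevant because it is planarised in step 14.

Step 12
Reactants: 16 methyl 2-methyl-5-(2-methyl-1,3-dioxolan-2-yl)-3-[2,5,5-trimethyl-2-(2-triisopropylsilyloxyethyl)cyclohexyl]pentanoate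
Product: 17 methyl 3-[2-(2-hydroxyethyl)-2,5,5-trimethylcyclohexyl]-2-methyl-5-(2-methyl-1,3-dioxolan-2-yl)pentanoate
Conditions: Bu4NF, THF, rt
Reagents that add atoms: none
Why: Fluoride desilylation frees the C10 alcohol; lactonisation onto the C8 ester would need an eight-membered ring and should not compete.

Step 13
Reactants: 17 methyl 3-[2-(2-hydroxyethyl)-2,5,5-trimethylcyclohexyl]-2-methyl-5-(2-methyl-1,3-dioxolan-2-yl)pentanoate
Product: 18 methyl 3-[2-(2-iodoethyl)-2,5,5-trimethylcyclohexyl]-2-methyl-5-(2-methyl-1,3-dioxolan-2-yl)pentanoate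
Conditions: I2, PPh3, imidazole, CH2Cl2, 0 °C → rt
Reagents that add atoms: iodine, II
Why: Appel-type (Garegg–Samuelsson) iodination of a primary alcohol; imidazole buffers the acid so the dioxolane survives.

Step 14
Reactants: 18 methyl 3-[2-(2-iodoethyl)-2,5,5-trimethylcyclohexyl]-2-methyl-5-(2-methyl-1,3-dioxolan-2-yl)pentanoate
Product: 20 methyl 2,4a,7,7-tetramethyl-1-[2-(2-methyl-1,3-dioxolan-2-yl)ethyl]decahydronaphthalene-2-carboxylate (trans-fused), via potassium ester enolate 19 (not isolated)
Conditions: KN(SiMe3)2, THF (0.01 M), −78 → 0 °C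
Reagents that add atoms: none
Why: KN(SiMe3)2 removes the C9 proton of the methyl ester, the only acidic C–H in 18, and the potassium enolate displaces iodide at C10 in an intramolecular SN2 reaction that forms C9–C10. The closest known reaction type is the cycloalkylation of ester enolates by ω-iodoalkyl chains, which gives cyclohexanes with a quaternary α-carbon. Ring C closes in the 6-exo-tet mode through a chair in which C12–C11 and C17–C18 are both equatorial on ring D, so the new decalin is trans-fused with the C12 methyl axial. The new stereocentre C9 is controlled by 1,3-allylic strain: C18–H lies in the enolate plane beside the enolate oxygen, which leaves C17 and its tether on one face only, so C10 bonds there and the C9 methyl ends axial and anti to C18–H, with the ester equatorial. The step needs C-alkylation to win over elimination and intermolecular reaction, which the primary iodide, the six-membered transition state and high dilution secure; both C9 epimers of 18 converge on the same enolate.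

Step 15
Reactants: 20 methyl 2,4a,7,7-tetramethyl-1-[2-(2-methyl-1,3-dioxolan-2-yl)ethyl]decahydronaphthalene-2-carboxylate
Product: 21 2,4a,7,7-tetramethyl-1-[2-(2-methyl-1,3-dioxolan-2-yl)ethyl]decahydronaphthalene-2-carbaldehyde (C8 aldehyde)
Conditions: i-Bu2AlH, CH2Cl2, −78 °C; aq. potassium sodium tartrate
Reagents that add atoms: none
Why: Partial reduction of a neopentylic ester, whose tetrahedral aluminate should be stable at −78 °C; the aldehyde has no α-hydrogen and cannot epimerise.

Step 16
Reactants: 22 (R)-4-(tert-butyldimethylsilyloxy)cyclopent-2-en-1-one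
Product: 23 tert-butyldimethyl{[(1R)-2-methyl-4-(trimethylsilyloxy)cyclopent-3-en-1-yl]oxy}silane (methyl trans to the silyloxy group)
Conditions: Me2CuLi (from MeLi, CuI), Me3SiCl, THF, −78 °C
Reagents that add atoms: methyllithium, [Li]C; chlorotrimethylsilane, C[Si](C)(C)Cl
Why: Organocuprate conjugate addition with in situ O-silylation places the C6 methyl group and fixes the enol ether regiochemistry; the new stereocentre is erased in step 17.

Step 17
Reactants: 23 tert-butyldimethyl{[(1R)-2-methyl-4-(trimethylsilyloxy)cyclopent-3-en-1-yl]oxy}silane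
Product: 24 (R)-4-(tert-butyldimethylsilyloxy)-3-methylcyclopent-2-en-1-one
Conditions: Pd(OAc)2 (1.05 equiv), MeCN, rt
Reagents that add atoms: none
Why: Saegusa–Ito oxidation of the regiodefined silyl enol ether to the β-methyl enone; the C5 stereocentre is not touched.

Step 18
Reactants: 24 (R)-4-(tert-butyldimethylsilyloxy)-3-methylcyclopent-2-en-1-one
Product: 26 (R)-2-bromo-4-(tert-butyldimethylsilyloxy)-3-methylcyclopent-2-en-1-one, via dibromo ketone 25 (not isolated)
Conditions: Br2, CH2Cl2, 0 °C; then Et3N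
Reagents that add atoms: bromine, BrBr
Why: Bromine addition followed by dehydrobromination is the standard α-bromination of a β-substituted enone and puts the halogen on C7.

Step 19
Reactants: 26 (R)-2-bromo-4-(tert-butyldimethylsilyloxy)-3-methylcyclopent-2-en-1-one
Product: 27 (R)-6-bromo-8-(tert-butyldimethylsilyloxy)-7-methyl-1,4-dioxaspiro[4.4]non-6-ene
Conditions: (Me3SiOCH2)2, Me3SiOTf (10 mol%), CH2Cl2, −78 → −20 °C
Reagents that add atoms: 1,2-bis(trimethylsilyloxy)ethane, C[Si](C)(C)OCCO[Si](C)(C)C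
Why: Noyori ketalisation masks the C3 ketone under aprotic conditions that keep the silyl ether, giving the precursor of an α-keto vinyl anion equivalent.

Step 20
Reactants: 27 (R)-6-bromo-8-(tert-butyldimethylsilyloxy)-7-methyl-1,4-dioxaspiro[4.4]non-6-ene; 21 2,4a,7,7-tetramethyl-1-[2-(2-methyl-1,3-dioxolan-2-yl)ethyl]decahydronaphthalene-2-carbaldehyde
Product: 29 allylic alcohols joining C7 of the dioxaspirononene to C8 of the decalin (both C8 epimers), via alkenyllithium 28 (not isolated)
Conditions: t-BuLi (2 equiv), Et2O, −78 °C; then 21, −78 °C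
Reagents that add atoms: none
Why: Bromine–lithium exchange and 1,2-addition of the alkenyllithium to a non-enolisable aldehyde forms C7–C8; both epimers are carried on because step 22 sets C8.

Step 21
Reactants: 29 allylic alcohols (both C8 epimers)
Product: 30 C8 ketone (enone conjugated with C7=C6)
Conditions: Dess–Martin periodinane, NaHCO3, CH2Cl2, rt
Reagents that add atoms: none
Why: Dess–Martin oxidation of a hindered allylic alcohol under buffered conditions that leave both ketals and the silyl ether.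

Step 22
Reactants: 30 C8 ketone
Product: 31 allylic alcohol with C8 configured as in the target
Conditions: i-Bu2AlH, CH2Cl2, −78 °C
Reagents that add atoms: none
Why: 1,2-Reduction of the hindered enone; by the Felkin–Anh model hydride should enter anti to C18 on the quaternary C9, which gives the target C8 configuration, the one disfavoured in the direct alkenyl addition.

Step 23
Reactants: 31 allylic alcohol (C5 silyl ether)
Product: 32 C5,C8-diol
Conditions: Bu4NF, THF, rt
Reagents that add atoms: none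
Why: Fluoride desilylation frees the ring allylic hydroxyl so that it can direct the next step.

Step 24
Reactants: 32 C5,C8-diol
Product: 33 saturated C5,C8-diol with C6 and C7 as in the target
Conditions: H2 (1–4 atm), [Ir(cod)(PCy3)(py)]PF6 (10–20 mol%), CH2Cl2, rt
Reagents that add atoms: none
Why: Hydroxyl-directed hydrogenation with a Crabtree-type cationic iridium catalyst; syn addition makes the C6 methyl and the C7–C8 bond cis, and both hydroxyls (C5 on the ring, C8 held on the same face by 1,3-allylic strain with the C6 methyl) should deliver hydrogen to the face away from C9.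

Step 25
Reactants: 33 saturated C5,C8-diol
Product: 34 C5,C8-bis(tert-butyldimethylsilyl) ether
Conditions: t-BuMe2SiOTf, 2,6-lutidine, CH2Cl2, −78 → 0 °C
Reagents that add atoms: tert-butyldimethylsilyl trifluoromethanesulfonate, CC(C)(C)[Si](C)(C)OS(=O)(=O)C(F)(F)F
Why: Silylation with the triflate reaches the hindered C8 alcohol and protects both oxygens, each β to the future C3 ketone, before the ketals are opened.

Step 26
Reactants: 34 C5,C8-bis(silyl ether) bis(ketal)
Product: 35 C2,C3-diketone
Conditions: PPTS, acetone/H2O (10:1), 50 °C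
Reagents that add atoms: water, O
Why: Mild acid hydrolysis opens both dioxolanes together and should leave the silyl ethers and the C7 stereocentre untouched.

Step 27
Reactants: 35 C2,C3-diketone
Product: 36 C5,C8-bis(tert-butyldimethylsilyl) ether of the target
Conditions: TiCl3(DME)1.5, Zn–Cu couple, DME, reflux; 35 added by syringe pump
Reagents that add atoms: none
Why: Intramolecular McMurry coupling; low-valent titanium joins the two ketones as a pinacolate and deoxygenates it to the tetrasubstituted C2=C3 alkene, closing the eight-membered ring B with the cis geometry the ring imposes.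

Step 28
Reactants: 36 C5,C8-bis(silyl ether) of the target
Product: 37 CNP0213887.1 (target)
Conditions: HF·pyridine, THF, 0 °C → rt
Reagents that add atoms: none
Why: Buffered fluoride desilylation frees both secondary alcohols without isomerising the tetrasubstituted alkene.

**Compound list**

1 | isoprene | C=CC(C)=C | starting material
2 | ethyl (E)-3-methyl-4-oxobut-2-enoate | CCOC(=O)/C=C(\C)C=O | starting material
3 | ethyl (1R,6R)-6-formyl-3,6-dimethylcyclohex-3-ene-1-carboxylate | CCOC(=O)[C@@H]1CC(C)=CC[C@@]1(C)C=O | intermediate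
4 | ethyl 6-ethenyl-3,6-dimethylcyclohex-3-ene-1-carboxylate (vinyl trans to ester) | CCOC(=O)[C@@H]1CC(C)=CC[C@@]1(C)C=C | intermediate
5 | ethyl 6-(2-hydroxyethyl)-3,6-dimethylcyclohex-3-ene-1-carboxylate | CCOC(=O)[C@@H]1CC(C)=CC[C@@]1(C)CCO | intermediate
6 | ethyl 3,6-dimethyl-6-[2-(triisopropylsilyloxy)ethyl]cyclohex-3-ene-1-carboxylate | CCOC(=O)[C@@H]1CC(C)=CC[C@@]1(C)CCO[Si](C(C)C)(C(C)C)C(C)C | intermediate
7 | ethyl 1,4-dimethyl-4-[2-(triisopropylsilyloxy)ethyl]bicyclo[4.1.0]heptane-3-carboxylate (cyclopropane face not defined) | CCOC(=O)[C@@H]1CC2(C)CC2C[C@@]1(C)CCO[Si](C(C)C)(C(C)C)C(C)C | intermediate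
8 | ethyl 2,5,5-trimethyl-2-[2-(triisopropylsilyloxy)ethyl]cyclohexane-1-carboxylate (ester trans to the arm) | CCOC(=O)[C@@H]1CC(C)(C)CC[C@@]1(C)CCO[Si](C(C)C)(C(C)C)C(C)C | intermediate
9 | 2,5,5-trimethyl-2-[2-(triisopropylsilyloxy)ethyl]cyclohexane-1-carbaldehyde | O=C[C@@H]1CC(C)(C)CC[C@@]1(C)CCO[Si](C(C)C)(C(C)C)C(C)C | intermediate
10 | dimethyl malonate | COC(=O)CC(=O)OC | starting material
11 | dimethyl 2-({2,5,5-trimethyl-2-[2-(triisopropylsilyloxy)ethyl]cyclohexyl}methylidene)propanedioate | COC(=O)C(C(=O)OC)=C[C@@H]1CC(C)(C)CC[C@@]1(C)CCO[Si](C(C)C)(C(C)C)C(C)C | intermediate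
12 | 2-(2-bromoethyl)-2-methyl-1,3-dioxolane | CC1(CCBr)OCCO1 | starting material
13 | [2-(2-methyl-1,3-dioxolan-2-yl)ethyl]magnesium bromide | CC1(CC[Mg]Br)OCCO1 | intermediate (not isolated)
14 | conjugate adduct, dimethyl malonate with C18 set | COC(=O)C(C(=O)OC)[C@@H](CCC1(C)OCCO1)[C@@H]1CC(C)(C)CC[C@@]1(C)CCO[Si](C(C)C)(C(C)C)C(C)C | intermediate
15 | C9-methylated malonate | COC(=O)C(C)(C(=O)OC)[C@@H](CCC1(C)OCCO1)[C@@H]1CC(C)(C)CC[C@@]1(C)CCO[Si](C(C)C)(C(C)C)C(C)C | intermediate
16 | methyl ester, silyl ether (both C9 epimers) | COC(=O)C(C)[C@@H](CCC1(C)OCCO1)[C@@H]1CC(C)(C)CC[C@@]1(C)CCO[Si](C(C)C)(C(C)C)C(C)C | intermediate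
17 | methyl ester, C10 alcohol (both C9 epimers) | COC(=O)C(C)[C@@H](CCC1(C)OCCO1)[C@@H]1CC(C)(C)CC[C@@]1(C)CCO | intermediate
18 | methyl 3-[2-(2-iodoethyl)-2,5,5-trimethylcyclohexyl]-2-methyl-5-(2-methyl-1,3-dioxolan-2-yl)pentanoate (both C9 epimers) | COC(=O)C(C)[C@@H](CCC1(C)OCCO1)[C@@H]1CC(C)(C)CC[C@@]1(C)CCI | intermediate
19 | potassium enolate of 18 | COC([O-])=C(C)[C@@H](CCC1(C)OCCO1)[C@@H]1CC(C)(C)CC[C@@]1(C)CCI.[K+] | intermediate (not isolated)
20 | methyl 2,4a,7,7-tetramethyl-1-[2-(2-methyl-1,3-dioxolan-2-yl)ethyl]decahydronaphthalene-2-carboxylate (trans-fused; C9 methyl axial) | COC(=O)[C@@]1(C)CC[C@]2(C)CCC(C)(C)C[C@H]2[C@@H]1CCC1(C)OCCO1 | intermediate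
21 | corresponding decalin-2-carbaldehyde (C8 aldehyde) | O=C[C@@]1(C)CC[C@]2(C)CCC(C)(C)C[C@H]2[C@@H]1CCC1(C)OCCO1 | intermediate
22 | (R)-4-(tert-butyldimethylsilyloxy)cyclopent-2-en-1-one | O=C1C=C[C@H](O[Si](C)(C)C(C)(C)C)C1 | starting material
23 | trans-3-methyl-4-(tert-butyldimethylsilyloxy)-1-(trimethylsilyloxy)cyclopent-1-ene | C[Si](C)(C)OC1=C[C@@H](C)[C@H](O[Si](C)(C)C(C)(C)C)C1 | intermediate
24 | (R)-4-(tert-butyldimethylsilyloxy)-3-methylcyclopent-2-en-1-one | O=C1C=C(C)[C@H](O[Si](C)(C)C(C)(C)C)C1 | intermediate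
25 | 2,3-dibromo-4-(tert-butyldimethylsilyloxy)-3-methylcyclopentan-1-one | O=C1C(Br)C(C)(Br)[C@H](O[Si](C)(C)C(C)(C)C)C1 | intermediate (not isolated)
26 | (R)-2-bromo-4-(tert-butyldimethylsilyloxy)-3-methylcyclopent-2-en-1-one | O=C1C(Br)=C(C)[C@H](O[Si](C)(C)C(C)(C)C)C1 | intermediate
27 | (R)-6-bromo-8-(tert-butyldimethylsilyloxy)-7-methyl-1,4-dioxaspiro[4.4]non-6-ene | BrC1=C(C)[C@H](O[Si](C)(C)C(C)(C)C)CC12OCCO2 | intermediate
28 | 6-lithio analogue of 27 | [Li]C1=C(C)[C@H](O[Si](C)(C)C(C)(C)C)CC12OCCO2 | intermediate (not isolated)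
29 | allylic alcohols, C7–C8 joined (both C8 epimers) | OC([C@@]1(C)CC[C@]2(C)CCC(C)(C)C[C@H]2[C@@H]1CCC1(C)OCCO1)C1=C(C)[C@H](O[Si](C)(C)C(C)(C)C)CC12OCCO2 | intermediate
30 | C8 ketone (enone) | O=C([C@@]1(C)CC[C@]2(C)CCC(C)(C)C[C@H]2[C@@H]1CCC1(C)OCCO1)C1=C(C)[C@H](O[Si](C)(C)C(C)(C)C)CC12OCCO2 | intermediate
31 | allylic alcohol, C8 as in target | O[C@@H]([C@@]1(C)CC[C@]2(C)CCC(C)(C)C[C@H]2[C@@H]1CCC1(C)OCCO1)C1=C(C)[C@H](O[Si](C)(C)C(C)(C)C)CC12OCCO2 | intermediate
32 | C5,C8-diol with C6=C7 | O[C@@H]([C@@]1(C)CC[C@]2(C)CCC(C)(C)C[C@H]2[C@@H]1CCC1(C)OCCO1)C1=C(C)[C@H](O)CC12OCCO2 | intermediate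
33 | saturated C5,C8-diol | O[C@@H]([C@@]1(C)CC[C@]2(C)CCC(C)(C)C[C@H]2[C@@H]1CCC1(C)OCCO1)[C@H]1[C@@H](C)[C@H](O)CC12OCCO2 | intermediate
34 | C5,C8-bis(silyl ether), bis(ketal) | CC(C)(C)[Si](C)(C)O[C@@H]([C@@]1(C)CC[C@]2(C)CCC(C)(C)C[C@H]2[C@@H]1CCC1(C)OCCO1)[C@H]1[C@@H](C)[C@H](O[Si](C)(C)C(C)(C)C)CC12OCCO2 | intermediate
35 | C2,C3-diketone | CC(C)(C)[Si](C)(C)O[C@@H]([C@@]1(C)CC[C@]2(C)CCC(C)(C)C[C@H]2[C@@H]1CCC(C)=O)[C@H]1[C@@H](C)[C@H](O[Si](C)(C)C(C)(C)C)CC1=O | intermediate
36 | C5,C8-bis(tert-butyldimethylsilyl) ether of the target | C/C1=C2\C[C@@H](O[Si](C)(C)C(C)(C)C)[C@H](C)[C@@H]2[C@@H](O[Si](C)(C)C(C)(C)C)[C@@]2(C)CC[C@]3(C)CCC(C)(C)C[C@H]3[C@@H]2CC1 | intermediate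
37 | CNP0213887.1 | C/C1=C2\C[C@@H](O)[C@H](C)[C@@H]2[C@@H](O)[C@@]2(C)CC[C@]3(C)CCC(C)(C)C[C@H]3[C@@H]2CC1 | target

**Step count**

Total: 28 steps. Longest linear sequence: 24 steps (steps 1–15 and 20–28). The ring A branch is steps 16–19.

**Steps most likely to fail**

1. Step 27 (McMurry ring closure). The reductive coupling may stall at the pinacol stage or turn intermolecular, because closing an eight-membered ring between two hindered ketones is slow. C7, which is α to the C3 ketone and cis to the C6 methyl, may also epimerise under the hot Lewis-acidic conditions. The fallback sets out from 35 and splits the coupling into two mild stages. SmI2 (divalent samarium) in THF at 0 °C and high dilution should give the chelation-controlled cis-pinacol F1. Thiophosgene and DMAP convert it into the cyclic thionocarbonate F2. Corey–Winter elimination with 1,3-dimethyl-2-phenyl-1,3,2-diazaphospholidine at 40 °C then gives the alkene and returns to the route at 36.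

2. Step 24 (directed hydrogenation). Hydrogen may fail to add to the tetrasubstituted double bond, or the acidic iridium hydride may ionise the allylic C8 alcohol or open a ketal. The fallback brings in the C6 methyl after the coupling, by conjugate addition, and sets C7 by protonation. It sets out from 22 and 21. Iodination of 22 (I2, pyridine) gives the iodo enone F3, and ketalisation as in step 19 gives the iodo ketal F4. Iodine–lithium exchange (t-BuLi) gives the alkenyllithium F5, which adds to 21 to give the allylic alcohols F6, and Dess–Martin oxidation gives the enone F7. Me2CuLi should add the methyl group to C6 anti to the C5 silyloxy group, giving the lithium enolate F8. Kinetic protonation at −78 °C from the face away from the new methyl group should give the ketone F9 with C7–H cis to C6–H. Reduction with i-Bu2AlH, in the same Felkin–Anh sense as step 22, gives the alcohol F10, and silylation with t-BuMe2SiOTf returns to the route at 34.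

3. Step 1 (Diels–Alder reaction). Regiocontrol may be poor and the cycloaddition slow, because the methyl group of 1 is a weak director against two acceptor groups that pull in opposite senses. The fallback sets out from 2 and uses a diene whose oxygen substituent fixes the regiochemistry, then makes the gem-dimethyl group from the resulting ketone. Under the same catalyst, 2 and 2-(trimethylsilyloxy)buta-1,3-diene should give the silyl enol ether adduct F11. Wittig methylenation gives the vinyl silyl enol ether F12. Hydroboration with 9-BBN, buffered peroxide work-up and dilute acid give the keto alcohol F13. Silylation with i-Pr3SiCl gives the keto silyl ether F14. Geminal dimethylation of the ketone with Me2TiCl2 (Reetz) returns to the route at 8.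

**Further compounds**

F1 | step 27 | cis-C2,C3-diol (pinacol) of the ring-B-closed bis(silyl ether); configuration at C2/C3 not assigned | CC1(O)C2(O)C[C@@H](O[Si](C)(C)C(C)(C)C)[C@H](C)[C@@H]2[C@@H](O[Si](C)(C)C(C)(C)C)[C@@]2(C)CC[C@]3(C)CCC(C)(C)C[C@H]3[C@@H]2CC1
F2 | step 27 | cyclic thionocarbonate of F1 | CC12OC(=S)OC13C[C@@H](O[Si](C)(C)C(C)(C)C)[C@H](C)[C@@H]3[C@@H](O[Si](C)(C)C(C)(C)C)[C@@]3(C)CC[C@]4(C)CCC(C)(C)C[C@H]4[C@@H]3CC2
F3 | step 24 | (R)-4-(tert-butyldimethylsilyloxy)-2-iodocyclopent-2-en-1-one | O=C1C(I)=C[C@H](O[Si](C)(C)C(C)(C)C)C1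
F4 | step 24 | (R)-8-(tert-butyldimethylsilyloxy)-6-iodo-1,4-dioxaspiro[4.4]non-6-ene | IC1=C[C@H](O[Si](C)(C)C(C)(C)C)CC12OCCO2
F5 | step 24 | 6-lithio analogue of F4 | [Li]C1=C[C@H](O[Si](C)(C)C(C)(C)C)CC12OCCO2
F6 | step 24 | des-methyl allylic alcohols (both C8 epimers) | OC([C@@]1(C)CC[C@]2(C)CCC(C)(C)C[C@H]2[C@@H]1CCC1(C)OCCO1)C1=C[C@H](O[Si](C)(C)C(C)(C)C)CC12OCCO2
F7 | step 24 | des-methyl C8 ketone (enone) | O=C([C@@]1(C)CC[C@]2(C)CCC(C)(C)C[C@H]2[C@@H]1CCC1(C)OCCO1)C1=C[C@H](O[Si](C)(C)C(C)(C)C)CC12OCCO2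
F8 | step 24 | lithium enolate after methyl addition at C6 | [Li+].[O-]C([C@@]1(C)CC[C@]2(C)CCC(C)(C)C[C@H]2[C@@H]1CCC1(C)OCCO1)=C1[C@@H](C)[C@H](O[Si](C)(C)C(C)(C)C)CC12OCCO2
F9 | step 24 | saturated C8 ketone with C6 and C7 as in the target | O=C([C@@]1(C)CC[C@]2(C)CCC(C)(C)C[C@H]2[C@@H]1CCC1(C)OCCO1)[C@H]1[C@@H](C)[C@H](O[Si](C)(C)C(C)(C)C)CC12OCCO2
F10 | step 24 | saturated C8 alcohol, C5 silyl ether | O[C@@H]([C@@]1(C)CC[C@]2(C)CCC(C)(C)C[C@H]2[C@@H]1CCC1(C)OCCO1)[C@H]1[C@@H](C)[C@H](O[Si](C)(C)C(C)(C)C)CC12OCCO2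
F11 | step 1 | ethyl (1R,6R)-6-formyl-6-methyl-3-(trimethylsilyloxy)cyclohex-3-ene-1-carboxylate | CCOC(=O)[C@@H]1CC(O[Si](C)(C)C)=CC[C@@]1(C)C=O
F12 | step 1 | ethyl 6-ethenyl-6-methyl-3-(trimethylsilyloxy)cyclohex-3-ene-1-carboxylate | CCOC(=O)[C@@H]1CC(O[Si](C)(C)C)=CC[C@@]1(C)C=C
F13 | step 1 | ethyl 2-(2-hydroxyethyl)-2-methyl-5-oxocyclohexane-1-carboxylate | CCOC(=O)[C@@H]1CC(=O)CC[C@@]1(C)CCO
F14 | step 1 | ethyl 2-methyl-5-oxo-2-[2-(triisopropylsilyloxy)ethyl]cyclohexane-1-carboxylate | CCOC(=O)[C@@H]1CC(=O)CC[C@@]1(C)CCO[Si](C(C)C)(C(C)C)C(C)C
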